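**Retrosynthetic overview**
1. Ring construction comes first and is done once for both rings: (E)-non-3-en-2-one 1 + dimethyl malonate 2 → Michael adduct 3 → Claisen ring closure to cyclohexanedione 4 → aromatization (via bromide 5) to methyl olivetolate 6. The key disconnection is the C–C bond between the malonate carbon and the enone β-carbon.
2. Ring A (acyl half) is cut back to 6 through methyl ether 7, benzyl ether 8 and acid 9. Ring B (phenol half) is cut back to 6 through olivetolic acid 10 and its benzyl ester 11.
3. The last disconnection is the depside ester C–O bond: acid 9 (activated as mixed anhydride 12) + the 4-OH of 11 → protected depside 13, then one hydrogenolysis to perlatolic acid 14.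
4. Order: the carbocycle is built and aromatized, the material is divided into the ring A and ring B branches, and the two aryl units are joined last; no other ring is formed.

Assumption: perlatolic acid has no stereocentre and no stereogenic double bond, so the achiral compound is the required single species; (E)-non-3-en-2-one is taken as a commercial flavour chemical.

**Route**

Step 1
Reactants: 1 (E)-non-3-en-2-one; 2 dimethyl malonate
Product: 4 methyl 2,4-dioxo-6-pentylcyclohexane-1-carboxylate, via Michael adduct 3 (not isolated)
Conditions: NaOMe (1.1 equiv), MeOH, reflux, 4 h; then aq. HCl, 0 °C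
Reagents that add atoms: none
Why: Intermolecular Michael addition of the malonate anion to the enone β-carbon forms the key C–C bond, and the methyl-ketone enolate of 3 then closes the ring by intramolecular Claisen condensation driven by the stabilized β-diketone enolate; the two new stereocentres form as a racemic mixture and are erased in step 2.

Step 2
Reactants: 4 methyl 2,4-dioxo-6-pentylcyclohexane-1-carboxylate
Product: 6 methyl 2,4-dihydroxy-6-pentylbenzoate (methyl olivetolate), via 3-bromo dione 5 (not isolated)
Conditions: Br2 (1.0 equiv), DMF, 0 °C, then 80 °C, 14 h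
Reagents that add atoms: none
Why: Oxidative aromatization by α-bromination of the cyclic 1,3-dione, then thermal dehydrobromination and enolization to the resorcinol; at 80 °C the ester is kept and no decarboxylation occurs.

Step 3
Reactants: 6 methyl 2,4-dihydroxy-6-pentylbenzoate
Product: 7 methyl 2-hydroxy-4-methoxy-6-pentylbenzoate
Conditions: MeI (1.1 equiv), K2CO3 (1.2 equiv), acetone, reflux
Reagents that add atoms: iodomethane (MeI), CI
Why: Williamson etherification is selective for the 4-OH because the 2-OH is hydrogen-bonded to the ester carbonyl, less acidic and more hindered.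

Step 4
Reactants: 7 methyl 2-hydroxy-4-methoxy-6-pentylbenzoate
Product: 8 methyl 2-(benzyloxy)-4-methoxy-6-pentylbenzoate
Conditions: BnBr (1.3 equiv), K2CO3 (2 equiv), DMF, 60 °C
Reagents that add atoms: benzyl bromide (BnBr), BrCc1ccccc1
Why: Williamson benzylation under more forcing conditions alkylates the remaining chelated phenol and masks it against self-acylation in the coupling.

Step 5
Reactants: 8 methyl 2-(benzyloxy)-4-methoxy-6-pentylbenzoate
Product: 9 2-(benzyloxy)-4-methoxy-6-pentylbenzoic acid
Conditions: KOH (6 equiv), DMSO/H2O 4:1, 90 °C; then aq. HCl, 0 °C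
Reagents that add atoms: potassium hydroxide (KOH), [K+].[OH-]
Why: Saponification of the di-ortho-substituted ester succeeds with poorly solvated hydroxide in DMSO, and the benzyl and methyl ethers are inert to base.

Step 6
Reactants: 6 methyl 2,4-dihydroxy-6-pentylbenzoate
Product: 10 2,4-dihydroxy-6-pentylbenzoic acid (olivetolic acid)
Conditions: KOH (6 equiv), H2O/MeOH 1:1, 70 °C, N2; then cold 1 M HCl to pH 2, 0 °C
Reagents that add atoms: potassium hydroxide (KOH), [K+].[OH-]
Why: Saponification under inert gas gives a phenoxide-carboxylate polyanion that resists decarboxylation in base, and cold acidification avoids the acid-promoted loss of CO2.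

Step 7
Reactants: 10 2,4-dihydroxy-6-pentylbenzoic acid
Product: 11 benzyl 2,4-dihydroxy-6-pentylbenzoate
Conditions: BnBr (1.05 equiv), KHCO3 (1.1 equiv), DMF, rt to 40 °C
Reagents that add atoms: benzyl bromide (BnBr), BrCc1ccccc1
Why: SN2 O-alkylation of the carboxylate only, because KHCO3 deprotonates the acid but not the phenols.

Step 8
Reactants: 9 2-(benzyloxy)-4-methoxy-6-pentylbenzoic acid; 11 benzyl 2,4-dihydroxy-6-pentylbenzoate
Product: 13 benzyl 4-{[2-(benzyloxy)-4-methoxy-6-pentylbenzoyl]oxy}-2-hydroxy-6-pentylbenzoate, via mixed trifluoroacetic anhydride 12 (not isolated)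
Conditions: TFAA (4 equiv), anhydrous toluene, rt, 3 h
Reagents that add atoms: none
Why: Depside esterification through the mixed anhydride acylates only the free, unhindered 4-OH of 11, since the 2-OH is hydrogen-bonded to the benzyl ester carbonyl and flanked by it.

Step 9
Reactants: 13 benzyl 4-{[2-(benzyloxy)-4-methoxy-6-pentylbenzoyl]oxy}-2-hydroxy-6-pentylbenzoate
Product: 14 perlatolic acid
Conditions: H2 (1 atm), 10% Pd/C, EtOAc, rt
Reagents that add atoms: none
Why: Catalytic hydrogenolysis removes the benzyl ether and the benzyl ester together while the aryl ester link, the methyl ether and both arenes are untouched at room temperature.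

**Compound list**
1 | (E)-non-3-en-2-one | CCCCC/C=C/C(C)=O | starting material
2 | dimethyl malonate | COC(=O)CC(=O)OC | starting material
3 | dimethyl 2-(2-oxononan-4-yl)malonate (racemic Michael adduct) | CCCCCC(CC(C)=O)C(C(=O)OC)C(=O)OC | intermediate
4 | methyl 2,4-dioxo-6-pentylcyclohexane-1-carboxylate (racemic, mainly as its enol) | CCCCCC1CC(=O)CC(=O)C1C(=O)OC | intermediate
5 | methyl 3-bromo-2,4-dioxo-6-pentylcyclohexane-1-carboxylate (stereoisomer mixture) | CCCCCC1CC(=O)C(Br)C(=O)C1C(=O)OC | intermediate
6 | methyl 2,4-dihydroxy-6-pentylbenzoate (methyl olivetolate) | CCCCCc1cc(O)cc(O)c1C(=O)OC | intermediate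
7 | methyl 2-hydroxy-4-methoxy-6-pentylbenzoate | CCCCCc1cc(OC)cc(O)c1C(=O)OC | intermediate
8 | methyl 2-(benzyloxy)-4-methoxy-6-pentylbenzoate | CCCCCc1cc(OC)cc(OCc2ccccc2)c1C(=O)OC | intermediate
9 | 2-(benzyloxy)-4-methoxy-6-pentylbenzoic acid | CCCCCc1cc(OC)cc(OCc2ccccc2)c1C(=O)O | intermediate
10 | 2,4-dihydroxy-6-pentylbenzoic acid (olivetolic acid) | CCCCCc1cc(O)cc(O)c1C(=O)O | intermediate
11 | benzyl 2,4-dihydroxy-6-pentylbenzoate | CCCCCc1cc(O)cc(O)c1C(=O)OCc1ccccc1 | intermediate
12 | 2-(benzyloxy)-4-methoxy-6-pentylbenzoic trifluoroacetic anhydride | CCCCCc1cc(OC)cc(OCc2ccccc2)c1C(=O)OC(=O)C(F)(F)F | intermediate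
13 | benzyl 4-{[2-(benzyloxy)-4-methoxy-6-pentylbenzoyl]oxy}-2-hydroxy-6-pentylbenzoate | CCCCCc1cc(OC(=O)c2c(OCc3ccccc3)cc(OC)cc2CCCCC)cc(O)c1C(=O)OCc1ccccc1 | intermediate
14 | perlatolic acid, 2-hydroxy-4-[(2-hydroxy-4-methoxy-6-pentylbenzoyl)oxy]-6-pentylbenzoic acid (achiral) | CCCCCc1cc(OC(=O)c2c(O)cc(OC)cc2CCCCC)cc(O)c1C(=O)O | target

**Step count and risks**
Total steps: 9. Longest linear sequence: 7 (steps 1, 2, 3, 4, 5, 8, 9); the ring B branch (steps 6, 7) joins at step 8.

Most likely to fail:

Step 8 (depside coupling of a hindered acid; possible acylation at the wrong oxygen or benzyl loss in the acidic medium). The fallback sets out from acid 9. Treatment with (COCl)2 and catalytic DMF in CH2Cl2 at 0 °C to rt gives 2-(benzyloxy)-4-methoxy-6-pentylbenzoyl chloride F1. This is isolated by evaporation and added at 0 °C to 11 and K2CO3 (1.1 equiv) in acetone, where only the more acidic 4-phenoxide is formed and acylated under basic, acid-free conditions. The route is rejoined at 13.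

Step 6 (saponification of 6 without losing CO2 from the β-resorcylic acid). The fallback sets out from 6 and deliberately completes the decarboxylation: aq. NaOH at reflux, then acidification and brief heating give 5-pentylbenzene-1,3-diol (olivetol) F2. This is re-carboxylated ortho to one hydroxyl and para to the other with methyl magnesium carbonate, MeOMgOCO2Me, in DMF at 120 °C, followed by cold HCl work-up. The magnesium chelate protects the salicylate until quench, and the route is rejoined at 10.

Step 2 (aromatization; under- or over-bromination with one equivalent of Br2). The fallback sets out from 4 and pushes bromination to a single defined product: Br2 (3 equiv) in AcOH at rt gives methyl 3,5-dibromo-2,4-dihydroxy-6-pentylbenzoate F3, which crystallizes. Reductive debromination with H2, Pd/C and NaOAc in MeOH then removes both aryl bromides, and the route is rejoined at 6.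

**Further compounds**
F1 | step 8 | 2-(benzyloxy)-4-methoxy-6-pentylbenzoyl chloride | CCCCCc1cc(OC)cc(OCc2ccccc2)c1C(Cl)=O
F2 | step 6 | 5-pentylbenzene-1,3-diol (olivetol) | CCCCCc1cc(O)cc(O)c1
F3 | step 2 | methyl 3,5-dibromo-2,4-dihydroxy-6-pentylbenzoate | CCCCCc1c(Br)c(O)c(Br)c(O)c1C(=O)OC
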